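The route rests on cutting the oxirane at its CH2 group. The key step exploits the fact that the quaternary oxirane carbon carries the benzene ring and the CH2OAc arm: it is the former carbonyl carbon of an aryl acetoxymethyl ketone, and the oxirane CH2 comes from a sulfoxonium ylide. One catalytic asymmetric methylene transfer forms the C(quaternary)–CH2 and O–CH2 bonds, closes the three-membered ring and sets the only stereocentre as (S). The precursor is 4-(acetoxyacetyl)-3-(triisopropylsilyloxy)benzyl pentanoate: both alkyl esters are in place and the phenol is masked as a silyl ether, which is exchanged for the isobutyrate in the last step.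

Key step: step 6

Assumption: the lanthanum–lithium binaphthoxide catalyst is taken to tell the two ketone substituents apart as it does in aryl methyl ketones (aryl as the large group, CH2OAc in the place of methyl), so the (S)-binaphthol complex is written for the (S)-oxirane; if a trial run, correlated with the tartrate-derived sample of the first fallback, shows the opposite sense, the (R)-binaphthol complex is used and nothing else changes.

Step 1
Reactants: 1 methyl 4-bromo-3-hydroxybenzoate
Product: 2 methyl 4-bromo-3-(triisopropylsilyloxy)benzoate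
Conditions: i-Pr3SiCl (1.2 equiv), imidazole (2.5 equiv), DMF, rt
Reagents that add atoms: chlorotriisopropylsilane, CC(C)[Si](Cl)(C(C)C)C(C)C
Why: Imidazole-mediated O-silylation of the phenol (Corey-type silyl ether formation) is the only reaction open to 1, and the bulky triisopropylsilyl ether is chosen because it has to withstand hydride, hot palladium chemistry, acetate and a basic ylide.

Step 2
Reactants: 2 methyl 4-bromo-3-(triisopropylsilyloxy)benzoate
Product: 3 [4-bromo-3-(triisopropylsilyloxy)phenyl]methanol
Conditions: i-Bu2AlH (2.5 equiv), CH2Cl2, −78 → 0 °C; aq. potassium sodium tartrate work-up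
Reagents that add atoms: none
Why: Ester-to-alcohol reduction with i-Bu2AlH should stop cleanly at the benzylic alcohol, the aryl bromide and the aryl silyl ether being inert to the hydride at these temperatures.

Step 3
Reactants: 3 [4-bromo-3-(triisopropylsilyloxy)phenyl]methanol
Product: 4 4-bromo-3-(triisopropylsilyloxy)benzyl pentanoate
Conditions: (n-BuCO)2O (1.2 equiv), Et3N, DMAP (cat.), CH2Cl2, 0 °C → rt
Reagents that add atoms: pentanoic anhydride, CCCCC(=O)OC(=O)CCCC
Why: DMAP-catalysed acylation (nucleophilic acyl transfer) of the only free hydroxyl group installs the pentanoate before any base-sensitive ketone is present.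

Step 4
Reactants: 4 4-bromo-3-(triisopropylsilyloxy)benzyl pentanoate; 5 tributyl(1-ethoxyvinyl)stannane
Product: 7 4-(bromoacetyl)-3-(triisopropylsilyloxy)benzyl pentanoate, via enol ether 6 (not isolated)
Conditions: Pd(PPh3)4 (zerovalent palladium, 5 mol %), 1,4-dioxane, 95 °C; then 0 °C, THF–H2O, NBS (1.1 equiv)
Reagents that add atoms: N-bromosuccinimide, O=C1CCC(=O)N1Br; water, O
Why: A Migita–Kosugi–Stille coupling joins the aryl bromide to the α-ethoxyvinyl group under neutral conditions that spare ester and silyl ether, and the electron-rich enol ether 6 is then brominated at its CH2 by NBS while water adds to the oxocarbenium ion and expels ethanol (hydrolytic bromination of an enol ether), so the bromomethyl ketone is reached without isolating the acid-labile enol ether.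

Step 5
Reactants: 7 4-(bromoacetyl)-3-(triisopropylsilyloxy)benzyl pentanoate
Product: 8 4-(acetoxyacetyl)-3-(triisopropylsilyloxy)benzyl pentanoate
Conditions: KOAc (1.5 equiv), DMF, 0 °C → rt
Reagents that add atoms: potassium acetate, CC(=O)[O-].[K+]
Why: SN2 displacement of the carbonyl-activated primary bromide by acetate is fast at 0 °C, a temperature at which acetate should not yet attack the hindered triisopropylsilyl group.

Step 6
Reactants: 8 4-(acetoxyacetyl)-3-(triisopropylsilyloxy)benzyl pentanoate; 9 trimethylsulfoxonium iodide
Product: 12 (S)-4-[2-(acetoxymethyl)oxiran-2-yl]-3-(triisopropylsilyloxy)benzyl pentanoate, via dimethyloxosulfonium methylide 10 (not isolated), via sulfoxonium betaine 11 (not isolated)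
Conditions: 9, NaH, THF, reflux, then filtration under argon to give 10 in THF; slow addition of 10 (1.2 equiv) to 8, LaLi3[(S)-1,1'-binaphthalene-2,2'-diolate]3 (trivalent lanthanum, 5 mol %), (2,4,6-(MeO)3C6H2)3P=O (5 mol %), 5 Å molecular sieves, THF, rt
Reagents that add atoms: none
Why: The ketone oxygen of 8, helped by the neighbouring acetate carbonyl, binds the lanthanum centre while a lithium binaphthoxide site positions ylide 10, whose carbon adds to one face of the C=O group to give betaine 11, and the metal-bound alkoxide then displaces dimethyl sulfoxide from the adjacent CH2. The closest known reaction is the asymmetric Corey–Chaykovsky epoxidation of aryl methyl ketones under LaLi3(binaphthoxide)3 with a triarylphosphine oxide, a known reaction applied here to a ketone whose small arm is CH2OAc in place of CH3. The oxirane is closed in the 3-exo-tet mode. The new quaternary stereocentre is set by the catalyst alone: the chiral binaphthoxide pocket tells the twisted ortho-silyloxyaryl group from the slim acetoxymethyl arm, and no stereocentre of the substrate takes part. The step needs enantiofacial selectivity and chemoselectivity for the ketone over the two alkyl esters; the α-acetoxy group makes the ketone the most electrophilic carbonyl, enolisation toward CH2OAc is reversible and destroys no stereocentre, and the bulky silyl ether, unlike an aryl ester that the ylide or the betaine alkoxide would be acylated by, leaves nothing easily transferable on the ortho oxygen. Only a small excess of ylide at room temperature is used so that a second methylene transfer does not enlarge the oxirane to an oxetane.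

Step 7
Reactants: 12 (S)-4-[2-(acetoxymethyl)oxiran-2-yl]-3-(triisopropylsilyloxy)benzyl pentanoate
Product: 14 (S)-4-[2-(acetoxymethyl)oxiran-2-yl]-3-(isobutyryloxy)benzyl pentanoate (CNP0107520.1), via caesium phenoxide 13 (not isolated)
Conditions: CsF (2.5 equiv), (i-PrCO)2O (3 equiv), DMF, 0 °C → rt
Reagents that add atoms: isobutyric anhydride, CC(C)C(=O)OC(=O)C(C)C
Why: Fluoride cleaves the aryl O–Si bond and phenoxide 13 is acylated as it forms by the anhydride present in excess (one-pot desilylative acylation), so it has no lifetime in which to push open the benzylic C–O bond of the oxirane, and the untouched stereocentre keeps its (S) configuration.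

Compound list
1 | methyl 4-bromo-3-hydroxybenzoate | COC(=O)c1ccc(Br)c(O)c1 | starting material
2 | methyl 4-bromo-3-(triisopropylsilyloxy)benzoate | COC(=O)c1ccc(Br)c(O[Si](C(C)C)(C(C)C)C(C)C)c1 | intermediate
3 | [4-bromo-3-(triisopropylsilyloxy)phenyl]methanol | OCc1ccc(Br)c(O[Si](C(C)C)(C(C)C)C(C)C)c1 | intermediate
4 | 4-bromo-3-(triisopropylsilyloxy)benzyl pentanoate | CCCCC(=O)OCc1ccc(Br)c(O[Si](C(C)C)(C(C)C)C(C)C)c1 | intermediate
5 | tributyl(1-ethoxyvinyl)stannane | CCCC[Sn](CCCC)(CCCC)C(=C)OCC | starting material
6 | 4-(1-ethoxyvinyl)-3-(triisopropylsilyloxy)benzyl pentanoate (enol ether) | CCCCC(=O)OCc1ccc(C(=C)OCC)c(O[Si](C(C)C)(C(C)C)C(C)C)c1 | intermediate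
7 | 4-(bromoacetyl)-3-(triisopropylsilyloxy)benzyl pentanoate | CCCCC(=O)OCc1ccc(C(=O)CBr)c(O[Si](C(C)C)(C(C)C)C(C)C)c1 | intermediate
8 | 4-(acetoxyacetyl)-3-(triisopropylsilyloxy)benzyl pentanoate | CCCCC(=O)OCc1ccc(C(=O)COC(C)=O)c(O[Si](C(C)C)(C(C)C)C(C)C)c1 | intermediate
9 | trimethylsulfoxonium iodide | C[S+](C)(C)=O.[I-] | starting material
10 | dimethyloxosulfonium methylide | CS(C)(=O)=C | intermediate
11 | sulfoxonium betaine, (2R)-1-acetoxy-3-(dimethyloxosulfonio)-2-[4-(pentanoyloxymethyl)-2-(triisopropylsilyloxy)phenyl]propan-2-olate | CCCCC(=O)OCc1ccc([C@@]([O-])(COC(C)=O)C[S+](C)(C)=O)c(O[Si](C(C)C)(C(C)C)C(C)C)c1 | intermediate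
12 | (S)-4-[2-(acetoxymethyl)oxiran-2-yl]-3-(triisopropylsilyloxy)benzyl pentanoate | CCCCC(=O)OCc1ccc([C@@]2(COC(C)=O)CO2)c(O[Si](C(C)C)(C(C)C)C(C)C)c1 | intermediate
13 | caesium (S)-2-[2-(acetoxymethyl)oxiran-2-yl]-5-(pentanoyloxymethyl)phenoxide | CCCCC(=O)OCc1ccc([C@@]2(COC(C)=O)CO2)c([O-])c1.[Cs+] | intermediate
14 | (S)-4-[2-(acetoxymethyl)oxiran-2-yl]-3-(isobutyryloxy)benzyl pentanoate (CNP0107520.1) | CCCCC(=O)OCc1ccc([C@@]2(COC(C)=O)CO2)c(OC(=O)C(C)C)c1 | target

Total step count: 7. Longest linear sequence: 7 steps (1 → 14).

Steps most likely to fail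

Step 6. The chiral pocket may discriminate poorly between the ortho-silyloxyaryl group and the acetoxymethyl arm, since this ketone lies outside the methyl ketone series. The basic ylide may also enolise the ketone and set off an acetyl shift. Acetyl or silyl may be passed to the betaine alkoxide before ring closure. The fallback sets out from 4 and comes back at 12. Stille coupling of 4 with 2-(tributylstannyl)prop-2-en-1-ol (Pd(PPh3)4, dioxane, 90 °C) should give 4-(3-hydroxyprop-1-en-2-yl)-3-(triisopropylsilyloxy)benzyl pentanoate F1. Sharpless asymmetric epoxidation (Ti(OiPr)4, D-(−)-diethyl tartrate, t-BuOOH, 4 Å molecular sieves, CH2Cl2, −20 °C) should deliver oxygen to the face from which allyl alcohol gives (R)-glycidol, giving (R)-4-[2-(hydroxymethyl)oxiran-2-yl]-3-(triisopropylsilyloxy)benzyl pentanoate F2. Acetylation (Ac2O, pyridine, DMAP, 0 °C) then gives 12; the descriptor changes to (S) only because CH2OAc outranks the oxirane CH2 whereas CH2OH does not. This sample also fixes the absolute configuration for the main route.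

Step 7. Cleavage of the hindered silyl ether may be slow, or acylation may not keep pace with it, so that the free phenoxide ionises the benzylic C–O bond of the oxirane or takes over the acetyl group. Fluoride or carboxylate may also open the ring. The fallback sets out from 4 and comes back at 14; it places the isobutyrate before the oxirane exists. CsF and (i-PrCO)2O in DMF should convert 4 into 4-bromo-3-(isobutyryloxy)benzyl pentanoate F3, the phenoxide having nothing to attack at that stage. Stille coupling with 2-(tributylstannyl)prop-2-en-1-ol should give 4-(3-hydroxyprop-1-en-2-yl)-3-(isobutyryloxy)benzyl pentanoate F4. Sharpless epoxidation with Ti(OiPr)4, D-(−)-diethyl tartrate and t-BuOOH at −20 °C should give (R)-4-[2-(hydroxymethyl)oxiran-2-yl]-3-(isobutyryloxy)benzyl pentanoate F5. Acetylation (Ac2O, pyridine, 0 °C) gives 14 directly.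

Step 5. Acetate may strip the silyl group, which sits ortho to the ketone and therefore leaves as a stabilised phenoxide; the freed phenoxide would then close onto the bromomethyl ketone. Base-induced self-condensation of the bromo ketone is a second risk. The fallback sets out from enol ether 6, isolated for this purpose by filtration through basic alumina after the coupling of step 4, and comes back at 8. Epoxidation of the enol ether with dimethyldioxirane in acetone (−40 → 0 °C) and aqueous work-up (Rubottom-type oxidation, with loss of ethanol) should give 4-(hydroxyacetyl)-3-(triisopropylsilyloxy)benzyl pentanoate F6. Acetylation (Ac2O, pyridine, DMAP, 0 °C) gives 8 without any halide or free acetate ion in the flask.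

Further compounds
F1 | step 6 | 4-(3-hydroxyprop-1-en-2-yl)-3-(triisopropylsilyloxy)benzyl pentanoate | CCCCC(=O)OCc1ccc(C(=C)CO)c(O[Si](C(C)C)(C(C)C)C(C)C)c1
F2 | step 6 | (R)-4-[2-(hydroxymethyl)oxiran-2-yl]-3-(triisopropylsilyloxy)benzyl pentanoate | CCCCC(=O)OCc1ccc([C@@]2(CO)CO2)c(O[Si](C(C)C)(C(C)C)C(C)C)c1
F3 | step 7 | 4-bromo-3-(isobutyryloxy)benzyl pentanoate | CCCCC(=O)OCc1ccc(Br)c(OC(=O)C(C)C)c1
F4 | step 7 | 4-(3-hydroxyprop-1-en-2-yl)-3-(isobutyryloxy)benzyl pentanoate | CCCCC(=O)OCc1ccc(C(=C)CO)c(OC(=O)C(C)C)c1
F5 | step 7 | (R)-4-[2-(hydroxymethyl)oxiran-2-yl]-3-(isobutyryloxy)benzyl pentanoate | CCCCC(=O)OCc1ccc([C@@]2(CO)CO2)c(OC(=O)C(C)C)c1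
F6 | step 5 | 4-(hydroxyacetyl)-3-(triisopropylsilyloxy)benzyl pentanoate | CCCCC(=O)OCc1ccc(C(=O)CO)c(O[Si](C(C)C)(C(C)C)C(C)C)c1
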